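**Strategy.** The cyclohexenone carbonyl carbon C1 and the quaternary carbon C6, together with the side-chain carbons CH(CH3)–CH(Ar) and the benzylic oxygen, are read as a γ-butyrolactone that serves as a chiral ketene equivalent. The six-membered ring is closed by an anionic [4+2] annulation: an α-sulfinyl carbanion acylates the lactone carbonyl (ring bond C1–C2) and the γ-carbon of the resulting β-keto sulfoxide dianion displaces the iodide at the other end of the same four-carbon unit (ring bond C5–C6). The precursors are a cis-4-methyl-5-aryl lactone and an (R)-4-iodo-3-methoxybutyl phenyl sulfoxide that already carries the C4 methoxy stereocentre; allylation and sulfoxide elimination complete the target.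

Key step: step 8

Assumption: the sense of induction of the (S)-phosphoric acid in step 1 and of the (S,S)-ligand in step 4 is taken as stated; if either proves opposite, the antipodal catalyst is used.

Ring atoms are numbered as in the final cyclohexenone (C1 = C=O, C2=C3, C4 = CH–OMe, C5 = CH2, C6 = quaternary carbon).

**Step 1**
Reactants: 1 3,4-dimethoxybenzaldehyde
Product: 2 (1S,2R)-1-(3,4-dimethoxyphenyl)-2-methylbut-3-en-1-ol
Conditions: (Z)-crotyl-B(pin) (1.2 equiv), (S)-3,3′-bis(2,4,6-triisopropylphenyl)-1,1′-binaphthyl-2,2′-diyl hydrogen phosphate (5 mol%), 4 Å molecular sieves, toluene, −30 °C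
Reagents that add atoms: (Z)-crotylboronic acid pinacol ester, C/C=C\CB1OC(C)(C)C(C)(C)O1
Why: Chiral phosphoric acid-catalysed crotylboration through a closed chair transition state, in which the Z-boronate fixes the syn relationship and the catalyst the 1S,2R absolute configuration.

**Step 2**
Reactants: 2 (1S,2R)-1-(3,4-dimethoxyphenyl)-2-methylbut-3-en-1-ol
Product: 3 (1S,2R)-1-(3,4-dimethoxyphenyl)-2-methylbutane-1,4-diol
Conditions: 9-borabicyclo[3.3.1]nonane (9-BBN, 2.2 equiv), THF, 0 °C → rt; then NaOH, H2O2, 0 °C
Reagents that add atoms: hydrogen peroxide, OO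
Why: Anti-Markovnikov hydroboration–oxidation of the terminal alkene (the first equivalent of borane is taken by the hydroxyl) should give the primary alcohol without touching the two stereocentres.

**Step 3**
Reactants: 3 (1S,2R)-1-(3,4-dimethoxyphenyl)-2-methylbutane-1,4-diol
Product: 4 (4R,5S)-5-(3,4-dimethoxyphenyl)-4-methyloxolan-2-one (cis-lactone)
Conditions: TEMPO (10 mol%), PhI(OAc)2 (2.5 equiv), CH2Cl2, rt
Reagents that add atoms: none
Why: Oxidative lactonisation of a 1,4-diol, in which the primary alcohol is oxidised selectively to the aldehyde, the lactol closes and is oxidised again; the cis relation of methyl and aryl is inherited from 2.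

**Step 4**
Reactants: 5 racemic 2-vinyloxirane
Product: 6 (2R)-2-methoxybut-3-en-1-ol
Conditions: MeOH (1.1 equiv), Pd2(dba)3·CHCl3 (1 mol%), (1S,2S)-N,N′-bis[2-(diphenylphosphino)benzoyl]cyclohexane-1,2-diamine (3 mol%), Et3B (1 mol%), CH2Cl2, rt
Reagents that add atoms: methanol, CO
Why: Tsuji–Trost-type dynamic kinetic asymmetric addition, in which zerovalent palladium ionises both epoxide enantiomers to interconverting π-allyl complexes and the boron co-catalyst delivers methoxide to the internal allyl carbon, so that the ligand sets the R ether centre (the future C4).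

**Step 5**
Reactants: 6 (2R)-2-methoxybut-3-en-1-ol
Product: 7 (2R)-2-methoxy-4-(phenylsulfanyl)butan-1-ol
Conditions: PhSH (1.1 equiv), AIBN (5 mol%), toluene, 80 °C
Reagents that add atoms: thiophenol, Sc1ccccc1
Why: Radical thiol–ene addition places sulfur on the terminal alkene carbon (anti-Markovnikov) and leaves the stereocentre untouched.

**Step 6**
Reactants: 7 (2R)-2-methoxy-4-(phenylsulfanyl)butan-1-ol
Product: 8 {[(3R)-4-iodo-3-methoxybutyl]sulfanyl}benzene
Conditions: I2, PPh3, imidazole, CH2Cl2, 0 °C
Reagents that add atoms: iodine, II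
Why: Appel-type iodination of the primary alcohol (SN2 at CH2, stereocentre not involved); the iodide is used directly.

**Step 7**
Reactants: 8 {[(3R)-4-iodo-3-methoxybutyl]sulfanyl}benzene
Product: 9 [(3R)-4-iodo-3-methoxybutane-1-sulfinyl]benzene (both configurations at sulfur)
Conditions: NaIO4 (1.05 equiv), MeOH–H2O, 0 °C → rt
Reagents that add atoms: sodium periodate, [Na+].[O-]I(=O)(=O)=O
Why: Periodate should oxidise the aryl alkyl sulfide to the sulfoxide without over-oxidation to the sulfone and without touching the alkyl iodide.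

**Step 8**
Reactants: 4 (4R,5S)-5-(3,4-dimethoxyphenyl)-4-methyloxolan-2-one; 9 [(3R)-4-iodo-3-methoxybutane-1-sulfinyl]benzene
Product: 12 (4S)-6-[(1S,2R)-1-(3,4-dimethoxyphenyl)-1-hydroxypropan-2-yl]-4-methoxy-2-(phenylsulfinyl)cyclohexan-1-one (mixture at C2, C6 and sulfur), via α-lithio sulfoxide 10 (not isolated), via acyclic iodo β-keto sulfoxide 11 (not isolated)
Conditions: 9 (1.3 equiv), LiN(i-Pr)2 (LDA, 1.3 equiv), THF, −78 °C; add 4, −78 °C; then LDA (2.3 equiv), DMPU, −78 → 0 °C
Reagents that add atoms: none
Why: LDA removes an α-sulfinyl proton of 9 to give carbanion 10, which adds to the lactone carbonyl of 4; this forms the C1–C2 ring bond while the acyl C–O bond is traded for the free benzylic alkoxide (Claisen-type acylation of an α-sulfinyl carbanion by a lactone, giving 11). Two further equivalents of LDA convert 11 into its alkoxide and the β-keto sulfoxide 1,3-dianion, whose γ-carbon displaces the primary iodide at the other end of the four-carbon unit and forms the C5–C6 bond (intramolecular form of the γ-alkylation of β-keto sulfoxide dianions). The ring closes in the 6-(enolendo)-exo-tet mode, the lithium-chelated Z-enolate holding the two chain ends cis. The stereocentres at C4 and in the side chain are carried in unchanged from 9 and 4; the new centres at C2 and C6 form as mixtures, which is harmless because C2 becomes sp2 in step 10 and C6 is planarised and set in step 9. The step needs addition of 10 to the lactone to outrun enolisation (low temperature, five-membered lactone) and γ-C-alkylation to beat α-C- or O-alkylation (dianion reactivity, six- against four-membered ring closure).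

**Step 9**
Reactants: 12 (4S)-6-[(1S,2R)-1-(3,4-dimethoxyphenyl)-1-hydroxypropan-2-yl]-4-methoxy-2-(phenylsulfinyl)cyclohexan-1-one
Product: 13 (4S,6S)-6-[(1S,2R)-1-(3,4-dimethoxyphenyl)-1-hydroxypropan-2-yl]-4-methoxy-2-(phenylsulfinyl)-6-(prop-2-en-1-yl)cyclohexan-1-one (mixture at C2 and sulfur)
Conditions: LDA (3.2 equiv), THF–DMPU, −78 → 0 °C; allyl bromide (1.1 equiv), −78 → −30 °C
Reagents that add atoms: allyl bromide, C=CCBr
Why: γ-Alkylation of the β-keto sulfoxide dianion (one further equivalent of base takes the hydroxyl), in which allyl bromide should attack C6 axially and so trans to the pseudo-equatorial C4 methoxy group, and anti to the aryl carbinol branch of the side chain, which allylic 1,3-strain (side-chain C–H eclipsing the enolate C–O) holds on the opposite face, so that both elements favour the 6S centre.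

**Step 10**
Reactants: 13 (4S,6S)-6-[(1S,2R)-1-(3,4-dimethoxyphenyl)-1-hydroxypropan-2-yl]-4-methoxy-2-(phenylsulfinyl)-6-(prop-2-en-1-yl)cyclohexan-1-one
Product: 14 (4S,6S)-6-[(1S,2R)-1-(3,4-dimethoxyphenyl)-1-hydroxypropan-2-yl]-4-methoxy-6-(prop-2-en-1-yl)cyclohex-2-en-1-one (target)
Conditions: toluene, CaCO3, 90 °C
Reagents that add atoms: none
Why: Thermal syn-elimination of benzenesulfenic acid from the α-sulfinyl ketone (sulfoxide pyrolysis) can only engage the C3 hydrogens and should give the conjugated C2=C3 enone, while the quaternary C6 blocks aromatisation.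

**Compound list**
1 | 3,4-dimethoxybenzaldehyde | COc1ccc(C=O)cc1OC | starting material
2 | (1S,2R)-1-(3,4-dimethoxyphenyl)-2-methylbut-3-en-1-ol | C=C[C@@H](C)[C@H](O)c1ccc(OC)c(OC)c1 | intermediate
3 | (1S,2R)-1-(3,4-dimethoxyphenyl)-2-methylbutane-1,4-diol | OCC[C@@H](C)[C@H](O)c1ccc(OC)c(OC)c1 | intermediate
4 | (4R,5S)-5-(3,4-dimethoxyphenyl)-4-methyloxolan-2-one | O=C1C[C@@H](C)[C@H](O1)c2ccc(OC)c(OC)c2 | intermediate
5 | racemic 2-vinyloxirane (butadiene monoepoxide) | C=CC1CO1 | starting material
6 | (2R)-2-methoxybut-3-en-1-ol | C=C[C@@H](OC)CO | intermediate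
7 | (2R)-2-methoxy-4-(phenylsulfanyl)butan-1-ol | OC[C@H](OC)CCSc1ccccc1 | intermediate
8 | {[(3R)-4-iodo-3-methoxybutyl]sulfanyl}benzene | IC[C@H](OC)CCSc1ccccc1 | intermediate
9 | [(3R)-4-iodo-3-methoxybutane-1-sulfinyl]benzene, both configurations at sulfur | IC[C@H](OC)CCS(=O)c1ccccc1 | intermediate
10 | {[(3R)-4-iodo-1-lithio-3-methoxybutyl]sulfinyl}benzene (not isolated) | IC[C@H](OC)CC([Li])S(=O)c1ccccc1 | intermediate
11 | (1S,2R,7R)-1-(3,4-dimethoxyphenyl)-1-hydroxy-8-iodo-7-methoxy-2-methyl-5-(phenylsulfinyl)octan-4-one, lithium salt in the flask (not isolated) | IC[C@H](OC)CC(S(=O)c1ccccc1)C(=O)C[C@@H](C)[C@H](O)c1ccc(OC)c(OC)c1 | intermediate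
12 | (4S)-6-[(1S,2R)-1-(3,4-dimethoxyphenyl)-1-hydroxypropan-2-yl]-4-methoxy-2-(phenylsulfinyl)cyclohexan-1-one, mixture at C2, C6 and sulfur | O=C1C(S(=O)c2ccccc2)C[C@@H](OC)CC1[C@@H](C)[C@H](O)c3ccc(OC)c(OC)c3 | intermediate
13 | (4S,6S)-6-[(1S,2R)-1-(3,4-dimethoxyphenyl)-1-hydroxypropan-2-yl]-4-methoxy-2-(phenylsulfinyl)-6-(prop-2-en-1-yl)cyclohexan-1-one, mixture at C2 and sulfur | C=CC[C@@]1([C@@H](C)[C@H](O)c2ccc(OC)c(OC)c2)C[C@H](OC)CC(S(=O)c2ccccc2)C1=O | intermediate
14 | (4S,6S)-6-[(1S,2R)-1-(3,4-dimethoxyphenyl)-1-hydroxypropan-2-yl]-4-methoxy-6-(prop-2-en-1-yl)cyclohex-2-en-1-one | C=CC[C@@]1([C@@H](C)[C@H](O)c2ccc(OC)c(OC)c2)C[C@H](OC)C=CC1=O | target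

**Total step count:** 10. **Longest linear sequence:** 7 steps (5 → 14, steps 4 to 10).

**Steps most likely to fail**

Step 8 (key annulation). The lithiated sulfoxide may act as a base and enolise the lactone instead of adding to it, or the β-keto sulfoxide monoanion may close through oxygen before the dianion forms. Fallback: the two bonds are made in the opposite order and in two operations. The lithium enolate of 4 (LDA, THF–DMPU, −78 °C) is alkylated with iodide 9 to give (3R,4R,5S)-5-(3,4-dimethoxyphenyl)-3-[(2S)-2-methoxy-4-(phenylsulfinyl)butyl]-4-methyloxolan-2-one F1. F1 is then closed by a Dieckmann-type condensation under equilibrating conditions (KOt-Bu, THF, 0 °C → rt), where the small equilibrium share of sulfinyl carbanion adds to the lactone and the acidic product drains the equilibrium. This sets out from 4 and 9 and comes back to the route at 12.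

Step 9 (allylation). Incomplete γ-deprotonation of the hindered tertiary C–H, alkylation at C2 or at oxygen, or insufficient facial selectivity at C6 would erode the 6S isomer. Fallback: 12 is first thermolysed (toluene, CaCO3, 90 °C) to (4S)-6-[(1S,2R)-1-(3,4-dimethoxyphenyl)-1-hydroxypropan-2-yl]-4-methoxycyclohex-2-en-1-one F2. The cross-conjugated lithium dienolate of F2 (LDA, 2.2 equiv, THF, −78 °C) is then allylated with allyl bromide. In that flatter ring the now allylic methoxy group shields one face, so trans alkylation is expected by analogy with 4-alkoxycyclohex-2-enone enolates. This sets out from 12 and comes back at 14.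

Step 4 (asymmetric methanol addition). Loss of enantiomeric purity through slow π-allyl equilibration, or attack at the terminal allyl carbon giving the linear ether. Fallback: 5 is resolved by hydrolytic kinetic resolution ((S,S)-(salen)Co(OAc), 0.55 equiv H2O, the catalyst enantiomer that leaves the S epoxide) to (2S)-2-vinyloxirane F3. F3 is opened by methanol at the allylic carbon with inversion (BF3·OEt2 cat., MeOH, −20 °C) to give 6. This sets out from 5 and comes back at 6.

**Further compounds**
F1 | step 8 | (3R,4R,5S)-5-(3,4-dimethoxyphenyl)-3-[(2S)-2-methoxy-4-(phenylsulfinyl)butyl]-4-methyloxolan-2-one | O=C1[C@H](C[C@H](OC)CCS(=O)c2ccccc2)[C@@H](C)[C@H](O1)c3ccc(OC)c(OC)c3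
F2 | step 9 | (4S)-6-[(1S,2R)-1-(3,4-dimethoxyphenyl)-1-hydroxypropan-2-yl]-4-methoxycyclohex-2-en-1-one | O=C1C=C[C@@H](OC)CC1[C@@H](C)[C@H](O)c2ccc(OC)c(OC)c2
F3 | step 4 | (2S)-2-vinyloxirane | C=C[C@H]1CO1
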